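All constants were drawn at random within sensible limits; the rest is arithmetic.

One litre of solution in these flasks takes up starting material from the solid substrate towards a solubility of 0.60 M, and the 1.5 M of solid charged is more than that.

    starting material + protic impurity → quenched substrate (k1 = 0.038 M⁻¹ s⁻¹, Ea1 = 65.0 kJ mol⁻¹)
    target → over-reaction product (k2 = 6.9 × 10⁻⁴ s⁻¹, Ea2 = 93.0 kJ mol⁻¹)
    starting material + reagent ⇌ isomer of the product (K3 = 1.4 M⁻¹, k3 = 0.0017 M⁻¹ s⁻¹, Ea3 = 77.0 kJ mol⁻¹, ΔH3 = 22.0 kJ mol⁻¹)
    starting material + reagent ⇌ target (K4 = 0.33 M⁻¹, k4 = 0.12 M⁻¹ s⁻¹, Ea4 = 72.0 kJ mol⁻¹, ΔH4 = −46.0 kJ mol⁻¹)
    solid substrate ⇌ starting material, rate k5*(cs5 - [starting material]) while solid is left; crystals form when [starting material] > cs5 (cs5 = 0.60 M, k5 = 0.32 s⁻¹)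
    (constants at 80 °C)

in all of them: solid substrate 1.5 M; reagent 1.65 M; protic impurity 0.300 M; time 50 s

| run | temperature |
|---|---|
| beta | 65 °C |
| delta | 80 °C |
| epsilon | 95 °C |

- solid substrate is a solid; its amount is given per volume of the solution
- all constants are for 80 °C and move with temperature by the activation energies and enthalpies
- at the start none of the solid substrate is in solution
- what has only dissolved of solid substrate counts as not reacted

1. the best flask by amount of target, in percent of the solid substrate charged; "all alike" if 1.5 percentage points covers them all (beta / delta / epsilon / all alike)
2. amount of target at the end, in percent of the solid substrate charged, beta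
3. amount of target at the end, in percent of the solid substrate charged, delta
4. amount of target at the end, in percent of the solid substrate charged, epsilon

Dissolution has a time constant of 3.12 s. With c(starting material) held at the solubility, the step to target relaxes, forward and back together, with a time constant of 2.30 s in delta and 11.7 s in beta. Each of these is shorter than the run of 50 s. At the reference temperature the step to target also has a larger rate constant than the step to the isomer of the product. This reckoning therefore holds c(starting material) at the solubility while solid remains, treats the step to target as a pre-equilibrium, and sets aside the reagent held as isomer of the product. With K the equilibrium constant of that step, c(target) = K · c(starting material) · (charged reagent − c(target)).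

Rearranged, this gives the solubility share, the part of the charged reagent held as target: Kc/(1 + Kc), with c the solubility.

In beta, K is 0.661 M⁻¹, so the solubility share is 28.4%. That means 0.469 M of target, or 31.2% of the solid charged. In this reckoning the solid in beta lasts: target, the solubility and the whole protic impurity together come to 1.37 M, less than the charge, with the isomer of the product set aside as before.

In delta, K is 0.33 M⁻¹, so the share is 16.5% and target is 18.2%, lower than in beta. The step to target is exothermic (−46.0 kJ mol⁻¹), so K falls further in epsilon, and this reckoning picks beta.

The forecast also chose beta, with 29.9%, 17% and 9% for beta, delta and epsilon, and it began from "Solid stays in excess in all three flasks". Its beta figure lies 1.3 percentage points below the reckoning here.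

The simulation gives beta as the best flask, with 29.5%, 17.1% and 8.99%, so the forecast held within its tolerance.

In beta at the asked time, the forward step to target alone gives starting material a half-life of 14 s, while the isomer step, both ways together, relaxes with a half-life of 7.85 min. At 50.0 s, beta holds 29.5% target against 1.21% isomer of the product. Solid substrate still stands at 23.6% there, and the solubility share's 31.2% lies 1.7 points above the simulated target. A neighbouring flask, beta with 2.8 M of reagent, keeps 3.40% of solid substrate, and the same share gives 53.0% target against its simulated 49.4%.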